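**Plan**

- Feature: ring A is a phloroglucinol with oxygens on the alternate carbons C5, C7 and C8a and the acyl carbon C4 on C4a, the pattern of a folded poly-β-keto chain. C4a–C8a is therefore a Claisen bond, and the geranyl carbon C6, between the oxygenated C5 and C7, is the central methine of a 1,3-diketone in the open chain.
- Cuts, in retrosynthetic order: the two B-ring MOM ethers; O1–C2 (oxa-Michael), opening ring C to a chalcone; C4a–C8a (Claisen), unfolding ring A into a methyl 3,5,7-triketo ester (chain C1 to C9 = C8a, C8, C7, C6, C5, C4a, C4, C3, C2); chain bonds C6–C7, C4–C5 and C4–geranyl; the C8=C9 alkene.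
- Forward: methyl acetoacetate is geranylated at its γ-carbon, acetylated at the same carbon, and acylated at the new terminal methyl with a cinnamoyl N-methoxy-N-methylamide made from 3,5-dihydroxybenzaldehyde (ring B). Ring A then closes by Claisen folding and ring C by oxa-Michael addition.
- Stereochemistry: the E-alkene of the side chain comes from geranyl bromide; the single stereocentre C2 (S) is set in the catalyst-controlled oxa-Michael closure.

Key step: step 6

Assumption: the quinidine-derived thiourea of step 7 is taken to be the pseudoenantiomer that induces the 2S configuration; if the sense of induction proved opposite, the quinine-derived pseudoenantiomer would be used under the same conditions.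

**Route**

Step 1
Reactants: 1 3,5-dihydroxybenzaldehyde
Product: 2 3,5-bis(methoxymethoxy)benzaldehyde
Conditions: MOMCl (2.5 equiv), i-Pr2NEt (3 equiv), CH2Cl2, 0 °C to rt
Reagents that add atoms: chloromethyl methyl ether (MOMCl), COCCl
Why: Williamson-type O-alkylation of the two phenols by the reactive α-chloro ether under amine base gives acetal ethers that are inert to the amide bases and the magnesium methoxide used later, while the aldehyde is untouched.

Step 2
Reactants: 2 3,5-bis(methoxymethoxy)benzaldehyde; 3 diethyl [2-(methoxy(methyl)amino)-2-oxoethyl]phosphonate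
Product: 4 (E)-3-[3,5-bis(methoxymethoxy)phenyl]-N-methoxy-N-methylprop-2-enamide
Conditions: NaH, THF, 0 °C to rt
Reagents that add atoms: none
Why: Horner–Wadsworth–Emmons olefination with a stabilised phosphonate carbanion is reliably E-selective for aromatic aldehydes and installs the cinnamoyl unit directly as an N-methoxy-N-methylamide, an acyl donor that stops at the ketone stage.

Step 3
Reactants: 5 methyl acetoacetate; 6 geranyl bromide
Product: 7 methyl (6E)-7,11-dimethyl-3-oxododeca-6,10-dienoate
Conditions: LiN(i-Pr)2 (2.1 equiv), THF, 0 °C; then 6, 0 °C to rt; aq NH4Cl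
Reagents that add atoms: none
Why: Alkylation of a β-keto ester dianion: the γ-carbanion is the most nucleophilic site and displaces the primary allylic bromide by SN2 at C1 without allylic transposition, so the E-geranyl chain is attached to chain C4 with its alkene geometry unchanged.

Step 4
Reactants: 7 methyl (6E)-7,11-dimethyl-3-oxododeca-6,10-dienoate; 8 N-methoxy-N-methylacetamide
Product: 9 methyl 4-geranyl-3,5-dioxohexanoate
Conditions: LiN(i-Pr)2 (2.2 equiv), THF, −78 to 0 °C; then 8, −78 to 0 °C; aq NH4Cl
Reagents that add atoms: none
Why: γ-Acylation of the β-keto ester dianion by an N-methoxy-N-methylamide: the chelated tetrahedral adduct persists until the quench, so the more acidic 1,3-diketone is not released in the presence of unreacted dianion, and C4 becomes the geranyl-bearing methine between the C3 and C5 carbonyls.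

Step 5
Reactants: 9 methyl 4-geranyl-3,5-dioxohexanoate; 4 (E)-3-[3,5-bis(methoxymethoxy)phenyl]-N-methoxy-N-methylprop-2-enamide
Product: 10 methyl (8E)-9-[3,5-bis(methoxymethoxy)phenyl]-4-geranyl-3,5,7-trioxonon-8-enoate
Conditions: LiN(i-Pr)2 (3.3 equiv), THF, −78 to 0 °C; then 4, −78 to −20 °C; AcOH then aq NH4Cl at −78 °C; crude product taken on without delay
Reagents that add atoms: none
Why: Polyanion acylation: in the trilithio derivative of 9 the last-formed carbanion at the terminal methyl (C6) is the least stabilised and most nucleophilic, and it adds to the amide carbonyl of 4 to give a chelated adduct that collapses to the C7 ketone only on protonation.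

Step 6
Reactants: 10 methyl (8E)-9-[3,5-bis(methoxymethoxy)phenyl]-4-geranyl-3,5,7-trioxonon-8-enoate
Product: 12 3'-geranyl-2',4',6'-trihydroxy-3,5-bis(methoxymethoxy)chalcone, via acylcyclohexane-1,3,5-trione 11 (not isolated)
Conditions: Mg(OMe)2 (excess), MeOH, 60 °C, argon; then ice-cold 1 M HCl, EtOAc
Reagents that add atoms: none
Why: Mg(OMe)2 turns 10 into a chelated polyenolate in which C6, the central carbon of the C5/C7 diketonate, adds to the C1 ester carbonyl; methoxide is expelled to give the trione 11, and threefold enolisation delivers the aromatic acylphloroglucinol, so the new bond C6–C1 of the chain is C4a–C8a of the target. The closest known reaction type is the intramolecular Claisen (Dieckmann-type) cyclisation of 3,5,7-triketo esters, and of the 4-hydroxy-2-pyranones formed from them, to acylphloroglucinols under magnesium alkoxide. Ring A closes in a 6-exo-trig mode at the ester carbonyl. No stereocentre is created, and the epimerisable C4 centre of 10 disappears on aromatisation. The step needs the Claisen fold to win over the aldol fold (C2 onto the C7 ketone, which would end in a stilbene-type resorcylate) and over lactonisation: the ester is the least enolised carbonyl of the chain, the C7 ketone is deactivated as part of a chelated cinnamoyl diketonate, any pyranone is reopened by methoxide, and the geranyl group on C4 destabilises the extended chelated C3/C5 diketonate by allylic 1,3-strain and so biases the chain toward the folded conformer in which C6 and C1 can bond. Aromatisation makes the closure irreversible, and the product stays an open chalcone phenoxide in the basic medium until the cold acidic quench.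

Step 7
Reactants: 12 3'-geranyl-2',4',6'-trihydroxy-3,5-bis(methoxymethoxy)chalcone
Product: 13 (2S)-2-[3,5-bis(methoxymethoxy)phenyl]-6-geranyl-5,7-dihydroxychroman-4-one
Conditions: N-[3,5-bis(trifluoromethyl)phenyl]-N'-[(9R)-6'-methoxycinchonan-9-yl]thiourea (10 mol%), PhMe–CH2Cl2, −20 °C
Reagents that add atoms: none
Why: Intramolecular oxa-Michael addition of a 2'-hydroxychalcone under bifunctional base/hydrogen-bond-donor catalysis (6-endo-trig): the quinuclidine nitrogen activates the hydroxyl flanked by hydrogen, which is the more acidic and less strongly chelated of the two ortho hydroxyls and so should close in preference to the geranyl-flanked one, while the thiourea holds the enone carbonyl so that the oxygen is delivered to one face of the β-carbon, setting C2 (S) under catalyst control.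

Step 8
Reactants: 13 (2S)-2-[3,5-bis(methoxymethoxy)phenyl]-6-geranyl-5,7-dihydroxychroman-4-one
Product: 14 Schizolaenone C
Conditions: 3 M HCl in MeOH, 40 °C
Reagents that add atoms: none
Why: Acid-catalysed transacetalisation of the aryl methoxymethyl ethers to methanol frees the two B-ring phenols; the B ring has no para oxygen that could assist ring opening or ionisation at C2, so the S centre should be retained, and the mild temperature is chosen to keep the geranyl alkenes from cyclising onto the flanking phenols.

**Compound list**

1 | 3,5-dihydroxybenzaldehyde | O=Cc1cc(O)cc(O)c1 | starting material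
2 | 3,5-bis(methoxymethoxy)benzaldehyde | O=Cc1cc(OCOC)cc(OCOC)c1 | intermediate
3 | diethyl [2-(methoxy(methyl)amino)-2-oxoethyl]phosphonate | CCOP(=O)(CC(=O)N(C)OC)OCC | starting material
4 | (E)-3-[3,5-bis(methoxymethoxy)phenyl]-N-methoxy-N-methylprop-2-enamide | CON(C)C(=O)/C=C/c1cc(OCOC)cc(OCOC)c1 | intermediate
5 | methyl acetoacetate (methyl 3-oxobutanoate) | COC(=O)CC(C)=O | starting material
6 | geranyl bromide, (2E)-1-bromo-3,7-dimethylocta-2,6-diene | CC(C)=CCC/C(C)=C/CBr | starting material
7 | methyl (6E)-7,11-dimethyl-3-oxododeca-6,10-dienoate | COC(=O)CC(=O)CC/C=C(\C)CCC=C(C)C | intermediate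
8 | N-methoxy-N-methylacetamide | CC(=O)N(C)OC | starting material
9 | methyl 4-geranyl-3,5-dioxohexanoate, methyl (6E)-4-acetyl-7,11-dimethyl-3-oxododeca-6,10-dienoate (C4 racemic, enolisable) | COC(=O)CC(=O)C(C/C=C(\C)CCC=C(C)C)C(C)=O | intermediate
10 | methyl (8E)-9-[3,5-bis(methoxymethoxy)phenyl]-4-[(2E)-3,7-dimethylocta-2,6-dien-1-yl]-3,5,7-trioxonon-8-enoate (C4 racemic, enolisable) | COC(=O)CC(=O)C(C/C=C(\C)CCC=C(C)C)C(=O)CC(=O)/C=C/c1cc(OCOC)cc(OCOC)c1 | intermediate
11 | 2-{(2E)-3-[3,5-bis(methoxymethoxy)phenyl]prop-2-enoyl}-4-[(2E)-3,7-dimethylocta-2,6-dien-1-yl]cyclohexane-1,3,5-trione (not isolated) | O=C1CC(=O)C(C/C=C(\C)CCC=C(C)C)C(=O)C1C(=O)/C=C/c1cc(OCOC)cc(OCOC)c1 | intermediate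
12 | 3'-geranyl-2',4',6'-trihydroxy-3,5-bis(methoxymethoxy)chalcone, (2E)-3-[3,5-bis(methoxymethoxy)phenyl]-1-{3-[(2E)-3,7-dimethylocta-2,6-dien-1-yl]-2,4,6-trihydroxyphenyl}prop-2-en-1-one | CC(C)=CCC/C(C)=C/Cc1c(O)cc(O)c(C(=O)/C=C/c2cc(OCOC)cc(OCOC)c2)c1O | intermediate
13 | (2S)-2-[3,5-bis(methoxymethoxy)phenyl]-6-[(2E)-3,7-dimethylocta-2,6-dien-1-yl]-5,7-dihydroxy-2,3-dihydro-4H-chromen-4-one | CC(C)=CCC/C(C)=C/Cc1c(O)cc2c(c1O)C(=O)C[C@@H](c1cc(OCOC)cc(OCOC)c1)O2 | intermediate
14 | Schizolaenone C, (2S)-2-(3,5-dihydroxyphenyl)-6-[(2E)-3,7-dimethylocta-2,6-dien-1-yl]-5,7-dihydroxy-2,3-dihydro-4H-chromen-4-one | CC(C)=CCC/C(C)=C/Cc1c(O)cc2c(c1O)C(=O)C[C@@H](c1cc(O)cc(O)c1)O2 | target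

**Step count**

Total: 8 steps. Longest linear sequence: 6 steps (5 to 7 to 9 to 10 to 12 to 13 to 14; the branch from 1 through 2 and 4 is equally long).

**Steps most likely to fail**

Step 7. The conjugate addition may proceed with poor facial selectivity, the flavanone may lose enantiomeric purity by reversible ring opening, and closure may also take place through the geranyl-flanked hydroxyl. The fallback sets out from 12 and returns at 13. The chalcone would be closed under thermodynamic control (NaOAc, EtOH, reflux) to the racemic 6-geranyl flavanone F1. The regioisomeric racemic 8-geranyl flavanone F2 would be removed on silica and returned to 12 by ring opening with aqueous KOH and cold acidification. F1 would then be resolved kinetically by asymmetric transfer hydrogenation with RuCl(p-cymene)[(R,R)-TsNCHPhCHPhNH2] (divalent ruthenium) in HCO2H–Et3N (5:2), EtOAc, rt. This is expected to reduce the 2R enantiomer to the cis-(2R,4R)-flavan-4-ol F3 and to leave the 2S ketone, which is 13.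

Step 6. The chain may fold in the aldol sense (C2 onto the C7 ketone), may lactonise to a 4-hydroxy-2-pyranone that does not reopen, or the chalcone may close non-selectively during work-up. The fallback sets out from 5 and 6, uses 8 and 4 as acyl donors, and returns at 12 by way of 11. Compound 5 would be alkylated at C2 with 6 (K2CO3, acetone) to methyl 2-geranylacetoacetate F4. The dianion of F4 (LiN(i-Pr)2, THF) would be acetylated with 8 to methyl 2-geranyl-3,5-dioxohexanoate F5, and the trianion of F5 acylated with 4 to the 2-geranyl triketo ester F6. Mg(OMe)2 in MeOH would then close F6 through the same trione 11 to 12. With the geranyl group on C2, the aldol fold would have to create a quaternary carbon that cannot aromatise, so only the Claisen fold leads to an aromatic product.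

Step 5. The polyanion may add in conjugate fashion to the unsaturated amide, the third deprotonation may be incomplete, or proton transfer may quench the carbanion before acylation. The fallback sets out from 4 and 9 and returns at 10. Compound 4 would be reduced with i-Bu2AlH (THF, −78 °C) to the cinnamaldehyde F7. The trianion of 9 would add to the aldehyde carbonyl of F7 to give the 7-hydroxy diketo ester F8; this is an aldol addition, in which 1,2-attack on an aldehyde is much faster than conjugate addition. The allylic alcohol of F8 would be oxidised with MnO2 in CH2Cl2 to the C7 ketone, which is 10.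

**Further compounds**

F1 | step 7 | racemic 2-[3,5-bis(methoxymethoxy)phenyl]-6-geranyl-5,7-dihydroxychroman-4-one | CC(C)=CCC/C(C)=C/Cc1c(O)cc2c(c1O)C(=O)CC(c1cc(OCOC)cc(OCOC)c1)O2
F2 | step 7 | racemic 2-[3,5-bis(methoxymethoxy)phenyl]-8-geranyl-5,7-dihydroxychroman-4-one | CC(C)=CCC/C(C)=C/Cc1c(O)cc(O)c2c1OC(c1cc(OCOC)cc(OCOC)c1)CC2=O
F3 | step 7 | (2R,4R)-2-[3,5-bis(methoxymethoxy)phenyl]-6-geranyl-3,4-dihydro-2H-chromene-4,5,7-triol | CC(C)=CCC/C(C)=C/Cc1c(O)cc2c(c1O)[C@H](O)C[C@H](c1cc(OCOC)cc(OCOC)c1)O2
F4 | step 6 | methyl 2-geranylacetoacetate, methyl (4E)-2-acetyl-5,9-dimethyldeca-4,8-dienoate | COC(=O)C(C/C=C(\C)CCC=C(C)C)C(C)=O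
F5 | step 6 | methyl 2-geranyl-3,5-dioxohexanoate | COC(=O)C(C/C=C(\C)CCC=C(C)C)C(=O)CC(C)=O
F6 | step 6 | methyl (8E)-9-[3,5-bis(methoxymethoxy)phenyl]-2-geranyl-3,5,7-trioxonon-8-enoate | COC(=O)C(C/C=C(\C)CCC=C(C)C)C(=O)CC(=O)CC(=O)/C=C/c1cc(OCOC)cc(OCOC)c1
F7 | step 5 | (E)-3-[3,5-bis(methoxymethoxy)phenyl]prop-2-enal | O=C/C=C/c1cc(OCOC)cc(OCOC)c1
F8 | step 5 | methyl (8E)-9-[3,5-bis(methoxymethoxy)phenyl]-4-geranyl-7-hydroxy-3,5-dioxonon-8-enoate | COC(=O)CC(=O)C(C/C=C(\C)CCC=C(C)C)C(=O)CC(O)/C=C/c1cc(OCOC)cc(OCOC)c1
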